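**Retrosynthetic overview**

- The strategy rests on reading the quinone ring C1(=O)–C2(OMe)=C3(indol-3-yl)–C4(=O)–C5(OMe)=C6(7-prenylindol-3-yl) as two pieces: a four-atom maleoyl unit C4(=O)–C5(OMe)=C6(aryl)–C1(=O) and a two-atom unit C2(OMe)=C3(indolyl), which is an alkyne at the ynol ether oxidation level.
- Key disconnection: bonds C1–C2 and C3–C4, made by a cobalt-mediated [4+2] union of a 3-methoxy-4-indolylcyclobutenedione with 1-Boc-3-(methoxyethynyl)indole; both methoxy groups and both indoles are in place beforehand.
- The cyclobutenedione comes from dimethyl squarate and the 3-indolyl Grignard reagent (addition, then trifluoroacetic anhydride transposition); the prenyl group comes from a Stille coupling on 7-bromoindole.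
- The ynol ether comes from N-Boc-3-iodoindole and methoxyethynylzinc chloride (Negishi coupling).
- Ring order: both indole bicycles are bought, the four-membered ring is bought as squarate, and the quinone ring is the only ring made (step 6); Boc removal comes last.

Key step: step 6

Remark: the target has no stereocentre and its only acyclic alkene carries two identical methyl groups, so no stereochemistry has to be set; tributyl(3-methylbut-2-en-1-yl)stannane, dimethyl squarate, iPrMgCl·LiCl and CoCl(PPh3)3 are taken as purchasable.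

**Route**

Step 1
Reactants: 1 7-bromo-1H-indole
Product: 2 7-(3-methylbut-2-en-1-yl)-1H-indole
Conditions: tributyl(3-methylbut-2-en-1-yl)stannane (1.3 equiv), Pd(PPh3)4 (5 mol %), DMF, 100 °C
Reagents that add atoms: tributyl(3-methylbut-2-en-1-yl)stannane, CCCC[Sn](CCCC)(CCCC)CC=C(C)C
Why: Migita–Kosugi–Stille coupling of the aryl bromide with the allylic stannane should give the linear prenyl group, because the prenylpalladium intermediate eliminates reductively at its unsubstituted terminus and the free indole N–H is tolerated.

Step 2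
Reactants: 2 7-(3-methylbut-2-en-1-yl)-1H-indole
Product: 4 tert-butyl 3-iodo-7-(3-methylbut-2-en-1-yl)indole-1-carboxylate, via 3-iodo-7-prenylindole 3 (not isolated)
Conditions: iodine (1.02 equiv), KOH, DMF, 0 °C to rt; then Boc2O, DMAP (cat.), rt
Reagents that add atoms: iodine, [I][I]; di-tert-butyl dicarbonate, CC(C)(C)OC(=O)OC(=O)OC(C)(C)C
Why: Electrophilic iodination at the most nucleophilic indole position C3 should be much faster than any reaction of iodine at the trisubstituted alkene, and the labile 3-iodoindole is stabilised at once by DMAP-catalysed N-acylation (carbamate formation).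

Step 3
Reactants: 4 tert-butyl 3-iodo-7-(3-methylbut-2-en-1-yl)indole-1-carboxylate; 5 dimethyl squarate (3,4-dimethoxycyclobut-3-ene-1,2-dione)
Product: 9 tert-butyl 3-(2-methoxy-3,4-dioxocyclobut-1-en-1-yl)-7-(3-methylbut-2-en-1-yl)indole-1-carboxylate, via indol-3-ylmagnesium chloride 6 (not isolated), via squarate adduct magnesium alkoxide 7 (not isolated), via adduct trifluoroacetate 8 (not isolated)
Conditions: iPrMgCl·LiCl (1.05 equiv), THF, −40 °C; add to 5 (1.2 equiv), THF, −78 to −40 °C; (CF3CO)2O, −78 °C; aq. NaHCO3, 0 °C
Reagents that add atoms: water, O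
Why: Iodine–magnesium exchange gives the 3-indolyl Grignard reagent, which adds 1,2 to one squarate carbonyl (racemic adduct, stereocentre lost again); trifluoroacetylation, ionisation to the methoxy-stabilised cyclobutenyl cation and hydrolysis on work-up should give the 3-methoxy-4-arylcyclobutenedione, the standard squarate addition–transposition sequence.

Step 4
Reactants: 10 1H-indole
Product: 12 tert-butyl 3-iodoindole-1-carboxylate, via 3-iodoindole 11 (not isolated)
Conditions: iodine (1.02 equiv), KOH, DMF, rt; then Boc2O, DMAP (cat.), rt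
Reagents that add atoms: iodine, [I][I]; di-tert-butyl dicarbonate, CC(C)(C)OC(=O)OC(=O)OC(C)(C)C
Why: C3-selective electrophilic iodination of indole followed by immediate N-Boc protection is a standard sequence that turns the unstable 3-iodoindole into a storable aryl iodide.

Step 5
Reactants: 13 chloroacetaldehyde dimethyl acetal (2-chloro-1,1-dimethoxyethane); 12 tert-butyl 3-iodoindole-1-carboxylate
Product: 16 tert-butyl 3-(methoxyethynyl)indole-1-carboxylate, via lithium methoxyacetylide 14 (not isolated), via methoxyethynylzinc chloride 15 (not isolated)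
Conditions: 13 (1.5 equiv), LiNEt2 (3 equiv per 13), THF, 0 °C; ZnCl2 (2.2 equiv per 13), 0 °C; 12, Pd(PPh3)4 (5 mol %), THF, rt; chromatography on Et3N-treated silica
Reagents that add atoms: none
Why: Double elimination and deprotonation of the chloroacetal give the lithium alkoxyacetylide, and transmetalation to zinc followed by Negishi coupling with the aryl iodide under zerovalent palladium catalysis should give the aryl ynol ether, the excess ZnCl2 holding the liberated methoxide so that the Boc group is not attacked.

Step 6
Reactants: 9 tert-butyl 3-(2-methoxy-3,4-dioxocyclobut-1-en-1-yl)-7-(3-methylbut-2-en-1-yl)indole-1-carboxylate; 16 tert-butyl 3-(methoxyethynyl)indole-1-carboxylate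
Product: 19 tert-butyl 3-[4-(1-tert-butoxycarbonylindol-3-yl)-2,5-dimethoxy-3,6-dioxocyclohexa-1,4-dien-1-yl]-7-(3-methylbut-2-en-1-yl)indole-1-carboxylate, via maleoylcobalt bis(triphenylphosphine) chloride 17 (not isolated), via maleoylcobalt dimethylglyoxime pyridine chloride 18 (not isolated)
Conditions: CoCl(PPh3)3 (1.1 equiv), PhCl, rt; dimethylglyoxime, pyridine, rt, concentrate; then 16 (1.5 equiv), CoCl2 (anhydrous, 1 equiv), 4 Å MS, ClCH2CH2Cl/MeCN, 60 °C; air, filtration through silica
Reagents that add atoms: none
Why: Proposed new method: monovalent cobalt in CoCl(PPh3)3 should add oxidatively into the strained acyl–acyl bond of 9 to give the five-membered trivalent-cobalt maleoyl metallacycle 17, and exchange of both phosphines for dimethylglyoxime and pyridine (18) leaves a complex in which the anhydrous Lewis acid CoCl2 opens a site for the alkyne. The ynol ether 16 should then coordinate and insert into one cobalt–acyl bond, and the resulting vinyl–cobalt bond eliminates reductively onto the second acyl, so the six-membered ring is closed by a metal-templated [4+2] union (first C–C bond by migratory insertion, ring closure by reductive elimination) directly at the quinone oxidation level, with no stereocentre formed. The closest known reaction type is the quinone synthesis from maleoyl- and phthaloylcobalt dimethylglyoxime complexes with simple alkynes; an aryl ynol ether as the alkyne and a 3-indolyl-substituted maleoyl complex are not established for it. The step needs regioselectivity (2,5- and not 2,6-placement of the two indoles): the acyl beside C–OMe is the more electrophilic one because the other acyl is a vinylogous ester, the Lewis acid binds the more basic vinylogous-ester oxygen and so further disfavours migration of that acyl, and the nucleophilic indolyl-bearing carbon of the polarised ynol ether should bond to the electrophilic acyl while the methoxy-bearing carbon goes to cobalt. The methyl ynol ether cannot fragment by a retro-ene path at 60 °C, and both Boc groups keep the indoles from competing as nucleophiles or ligands.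

Step 7
Reactants: 19 tert-butyl 3-[4-(1-tert-butoxycarbonylindol-3-yl)-2,5-dimethoxy-3,6-dioxocyclohexa-1,4-dien-1-yl]-7-(3-methylbut-2-en-1-yl)indole-1-carboxylate
Product: 20 2,5-dimethoxy-3-(1H-indol-3-yl)-6-[7-(3-methylbut-2-en-1-yl)-1H-indol-3-yl]cyclohexa-2,5-diene-1,4-dione
Conditions: neat, 180 °C, Ar
Reagents that add atoms: none
Why: Thermolysis of the two indole N-tert-butyl carbamates by cyclic elimination should release 2-methylpropene and carbon dioxide without acid or base, so the methoxyquinone (a vinylogous ester) and the prenyl alkene are left untouched.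

**Compound list**

1 | 7-bromo-1H-indole | Brc1cccc2cc[nH]c12 | starting material
2 | 7-(3-methylbut-2-en-1-yl)-1H-indole | CC(C)=CCc1cccc2cc[nH]c12 | intermediate
3 | 3-iodo-7-(3-methylbut-2-en-1-yl)-1H-indole | CC(C)=CCc1cccc2c(I)c[nH]c12 | intermediate
4 | tert-butyl 3-iodo-7-(3-methylbut-2-en-1-yl)indole-1-carboxylate | CC(C)=CCc1cccc2c(I)cn(C(=O)OC(C)(C)C)c12 | intermediate
5 | dimethyl squarate (3,4-dimethoxycyclobut-3-ene-1,2-dione) | COC1=C(OC)C(=O)C1=O | starting material
6 | [1-(tert-butoxycarbonyl)-7-(3-methylbut-2-en-1-yl)indol-3-yl]magnesium chloride (LiCl complex) | CC(C)=CCc1cccc2c([Mg]Cl)cn(C(=O)OC(C)(C)C)c12 | intermediate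
7 | chloromagnesium alkoxide of racemic tert-butyl 3-(1-hydroxy-2,3-dimethoxy-4-oxocyclobut-2-en-1-yl)-7-(3-methylbut-2-en-1-yl)indole-1-carboxylate | COC1=C(OC)C(O[Mg]Cl)(c2cn(C(=O)OC(C)(C)C)c3c(CC=C(C)C)cccc23)C1=O | intermediate
8 | trifluoroacetate ester of the racemic squarate adduct | COC1=C(OC)C(OC(=O)C(F)(F)F)(c2cn(C(=O)OC(C)(C)C)c3c(CC=C(C)C)cccc23)C1=O | intermediate
9 | tert-butyl 3-(2-methoxy-3,4-dioxocyclobut-1-en-1-yl)-7-(3-methylbut-2-en-1-yl)indole-1-carboxylate | COC1=C(c2cn(C(=O)OC(C)(C)C)c3c(CC=C(C)C)cccc23)C(=O)C1=O | intermediate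
10 | 1H-indole | c1ccc2[nH]ccc2c1 | starting material
11 | 3-iodo-1H-indole | Ic1c[nH]c2ccccc12 | intermediate
12 | tert-butyl 3-iodoindole-1-carboxylate | CC(C)(C)OC(=O)n1cc(I)c2ccccc12 | intermediate
13 | chloroacetaldehyde dimethyl acetal (2-chloro-1,1-dimethoxyethane) | COC(CCl)OC | starting material
14 | lithium methoxyacetylide | COC#C[Li] | intermediate
15 | methoxyethynylzinc chloride | COC#C[Zn]Cl | intermediate
16 | tert-butyl 3-(methoxyethynyl)indole-1-carboxylate | COC#Cc1cn(C(=O)OC(C)(C)C)c2ccccc12 | intermediate
17 | chlorobis(triphenylphosphine) maleoylcobalt metallacycle, five-membered ring Co–C(=O)–C(OMe)=C(aryl)–C(=O), trivalent cobalt | COC1=C(c2cn(C(=O)OC(C)(C)C)c3c(CC=C(C)C)cccc23)C(=O)[Co-2](Cl)([P+](c2ccccc2)(c2ccccc2)c2ccccc2)([P+](c2ccccc2)(c2ccccc2)c2ccccc2)C1=O | intermediate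
18 | chloro(dimethylglyoxime)(pyridine) maleoylcobalt metallacycle, trivalent cobalt | COC1=C(c2cn(C(=O)OC(C)(C)C)c3c(CC=C(C)C)cccc23)C(=O)[Co-3]2(Cl)([n+]3ccccc3)([N+](O)=C(C)C(C)=[N+]2O)C1=O | intermediate
19 | tert-butyl 3-[4-(1-tert-butoxycarbonylindol-3-yl)-2,5-dimethoxy-3,6-dioxocyclohexa-1,4-dien-1-yl]-7-(3-methylbut-2-en-1-yl)indole-1-carboxylate | COC1=C(c2cn(C(=O)OC(C)(C)C)c3ccccc23)C(=O)C(OC)=C(c2cn(C(=O)OC(C)(C)C)c3c(CC=C(C)C)cccc23)C1=O | intermediate
20 | 2,5-dimethoxy-3-(1H-indol-3-yl)-6-[7-(3-methylbut-2-en-1-yl)-1H-indol-3-yl]cyclohexa-2,5-diene-1,4-dione (CNP0256613.0) | COC1=C(c2c[nH]c3ccccc23)C(=O)C(OC)=C(c2c[nH]c3c(CC=C(C)C)cccc23)C1=O | target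

**Step count and risks**

Total step count: 7. Longest linear sequence: 5 steps (steps 1, 2, 3, 6, 7).

Steps most likely to fail:

Step 6. The alkyne may insert with the opposite orientation or into the other cobalt–acyl bond, which would place the two indoles 2,6 instead of 2,5. The Lewis acid may also hydrate or oligomerise the ynol ether before it inserts, and oxidative addition into the hindered, donor-substituted dione may be slow. The fallback uses known indole–quinone chemistry; it sets out from indole 10 and 7-prenylindole 2, comes back to the route at target 20, and so also replaces step 7. Acid-promoted conjugate addition of 10 to 2,5-dichloro-1,4-benzoquinone (cat. HCl, THF, rt) gives 2,5-dichloro-3-(1H-indol-3-yl)benzene-1,4-diol F1. Oxidation with DDQ gives 2,5-dichloro-3-(1H-indol-3-yl)-1,4-benzoquinone F2. A second conjugate addition, of 2 at the remaining C–H position (AcOH, rt), gives 2,5-dichloro-3-(1H-indol-3-yl)-6-[7-(3-methylbut-2-en-1-yl)-1H-indol-3-yl]benzene-1,4-diol F3. Oxidation with Ag2CO3 on Celite gives 2,5-dichloro-3-(1H-indol-3-yl)-6-[7-(3-methylbut-2-en-1-yl)-1H-indol-3-yl]-1,4-benzoquinone F4. NaOMe in MeOH/THF then replaces both vinylogous acyl chlorides by addition–elimination to give 20.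

Step 5. Liberated methoxide or amide may attack the Boc carbonyl, the electron-rich ynol ether may be hydrated to the ester on work-up or chromatography, and the alkynylzinc may homocouple. The fallback builds the ynol ether by elimination instead of cross-coupling; it sets out from indole 10 and comes back at 16. C3-acylation of 10 with methoxyacetyl chloride and Et2AlCl (CH2Cl2, 0 °C) gives 1-(1H-indol-3-yl)-2-methoxyethanone F5. Boc2O and DMAP give tert-butyl 3-(methoxyacetyl)indole-1-carboxylate F6. LiN(SiMe3)2 and PhNTf2 (THF, −78 °C) give, through the chelated enolate, tert-butyl 3-[(Z)-2-methoxy-1-(trifluoromethylsulfonyloxy)ethenyl]indole-1-carboxylate F7. Anti-elimination with KOtBu (THF, −78 °C) gives 16.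

Step 1. Allylic transposition at palladium may give the reverse-prenyl (1,1-dimethylallyl) isomer, a palladium hydride may move the alkene into conjugation with the arene, and oxidative addition next to the free N–H may be slow. The fallback builds the prenyl group by metathesis; it sets out from 7-bromoindole 1 and comes back at 2. Stille coupling of 1 with allyltributylstannane (Pd(PPh3)4, DMF, 100 °C), where transposition is degenerate, gives 7-allyl-1H-indole F8. Cross-metathesis with excess 2-methylbut-2-ene (second-generation Grubbs catalyst, CH2Cl2, 40 °C) gives 2.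

**Further compounds**

F1 | step 6 | 2,5-dichloro-3-(1H-indol-3-yl)benzene-1,4-diol | Oc1c(Cl)c(-c2c[nH]c3ccccc23)c(O)c(Cl)c1
F2 | step 6 | 2,5-dichloro-3-(1H-indol-3-yl)-1,4-benzoquinone | O=C1C(Cl)=C(c2c[nH]c3ccccc23)C(=O)C(Cl)=C1
F3 | step 6 | 2,5-dichloro-3-(1H-indol-3-yl)-6-[7-(3-methylbut-2-en-1-yl)-1H-indol-3-yl]benzene-1,4-diol | Oc1c(Cl)c(-c2c[nH]c3ccccc23)c(O)c(Cl)c1-c4c[nH]c5c(CC=C(C)C)cccc45
F4 | step 6 | 2,5-dichloro-3-(1H-indol-3-yl)-6-[7-(3-methylbut-2-en-1-yl)-1H-indol-3-yl]-1,4-benzoquinone | O=C1C(Cl)=C(c2c[nH]c3ccccc23)C(=O)C(Cl)=C1c1c[nH]c2c(CC=C(C)C)cccc12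
F5 | step 5 | 1-(1H-indol-3-yl)-2-methoxyethanone | COCC(=O)c1c[nH]c2ccccc12
F6 | step 5 | tert-butyl 3-(methoxyacetyl)indole-1-carboxylate | COCC(=O)c1cn(C(=O)OC(C)(C)C)c2ccccc12
F7 | step 5 | tert-butyl 3-[(Z)-2-methoxy-1-(trifluoromethylsulfonyloxy)ethenyl]indole-1-carboxylate | CO/C=C(\OS(=O)(=O)C(F)(F)F)c1cn(C(=O)OC(C)(C)C)c2ccccc12
F8 | step 1 | 7-allyl-1H-indole | C=CCc1cccc2cc[nH]c12
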